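## The problem

Target 15 is the 4-hydroxy-3-methoxybenzoate (vanillate) of a germacra-1(10),4-dien-6-ol. It is a single ten-membered carbocycle, numbered here C6 (ester carbinol), C5=C4 (methyl), C3, C2, C1=C10 (methyl), C9, C8 and C7 (isopropyl), with no second ring to template its closure. Both trisubstituted ring alkenes are Z. The usual germacrane entries (four-carbon oxy-Cope expansion of six-membered divinyl carbinols, E-selective olefinations) do not deliver this geometry, and closing a ten-membered ring from an open chain works against entropy and transannular strain. The two adjacent stereocenters, C6 (R) and C7 (S), carry the ester oxygen and the isopropyl group cis on the ring. At the ketone oxidation level C7 is alpha to C6 and epimerizable, so both centers can be set in one reduction: the C7 substituent steers hydride to the opposite face of C6 and a chiral catalyst selects the enantiomer. Several groups are fragile. The allylic C6 ester can ionize, the 1(10),4-diene cyclizes across the ring under acid and is a Cope-competent cyclodeca-1,5-diene on strong heating, a Z beta-methyl enone can lose its geometry through its extended enolate, and the phenol must be masked during acylation. The enabling feature is that C6, C5, C4, C3, C2, C1, C10 and C9, with both Z alkenes and both methyl groups, are the eight ring atoms of the isoprene dimer 1,5-dimethylcycloocta-1,5-diene. Only C7–C8 has to be inserted between C6 and C9, and C9 is allylic to C10=C1, so it can migrate from C6 to a vinyl terminus as an allyl-anion-like group.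

## Retrosynthesis

**15 to 14.** The O–Si bond of the phenol is cut last. A silyl ether is preferred to a benzyl ether (hydrogenolysis would touch the alkenes) and to an acetate (an aryl acetate is itself an acyl donor). Buffered fluoride is the only demand on the forward step, and it leaves the allylic ester and both alkenes alone.

**14 to 10 and 13.** The acyl C–O bond of the ester is cut, giving alcohol 10, which holds all fifteen ring and side-chain carbons and both stereocenters, and the protected acid 13. A Mitsunobu coupling is not used because it would require the C6 epimer and invites allylic transposition. The forward step must acylate a hindered secondary allylic alcohol with retention and without ionizing C6–O.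

**13 to 11.** Both Si–O bonds are cut back to vanillic acid 11. The forward step silylates phenol and acid (12), then hydrolyses only the labile silyl ester.

**10 to 9.** The C6–H bond is cut, and with it the fixed configuration at C7, which leads to ketone 9, racemic at C7. This is preferred to any plan that fixes C7 earlier, because the ring-forming step ends in the C6=C7 enolate and cannot hold a C7 configuration. The precursors then contain no stereocenter that must be controlled. The forward step must reduce C=O and not C=C, epimerize C7 faster than the slow-reacting enantiomer is reduced, and deliver hydride anti to the isopropyl group.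

**9 to 6.** In the retro direction C8–C9 is cut and C6–C9 re-formed, contracting the ring from ten to eight and turning the ketone into tertiary dienol 6 (in the forward sense through alkoxide 7 and enolate 8). Cutting C6–C7 or C2–C3 instead would give open chains in which both Z alkenes must be built and a ten-membered ring closed. The four-carbon oxy-Cope expansion of a six-membered divinyl carbinol would place C1=C10 trans. Here the precursor is an eight-membered ring that already carries both Z alkenes. The forward step must favour the [1,3] shift of C9 to C8 over the [3,3] shift (C8 to C1) and over bonding at C4, and must keep C1=C10 cis.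

**6 to 2 and 3.** The C6–C7 bond is cut, giving dienone 2 and the vinyl nucleophile made from bromide 3 (lithium reagent 4, cerium reagent 5). The forward step needs clean 1,2-addition to a ketone whose C9 methylene is both alpha to the carbonyl and allylic, hence a weakly basic organocerium.

**2 to 1.** The C6=O group is removed, leaving the commercial diene 1. Its twofold symmetry makes the two CH2 groups next to a CH= carbon equivalent, so the forward step only has to choose that type of CH2 over the one next to the methyl-bearing alkene carbon and stop after one oxidation.

## Roads not taken

**Alternative 1:** The cut is C2–C3. The open-chain Z,Z chloro sulfone A2 has C2 as a CH2SO2Ph group next to C1=C10 and C3 as a primary allylic chloride. In the forward step a strong amide base at high dilution would form the sulfonyl-stabilized allyl anion, which displaces chloride to give the ten-membered sulfone A1. Reductive desulfonylation, desilylation and acylation would follow.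
- Merits: C6 and C7 are set early in an open chain by an auxiliary-controlled aldol, so the absolute configuration does not hang on a late catalytic step. Sulfone alkylation is a proven way to close ten-membered rings, and no sigmatropic side path exists.
- Weak points: both Z trisubstituted alkenes of A2 must be made by separate stereoselective steps and kept through a Z allylic chloride and a Z allylic sulfone. The allyl anion can alkylate at either end and the chloride can react in SN2 or SN2' fashion. Removing a sulfonyl group that sits allylic to C1=C10 risks shifting or isomerizing that alkene. The sequence is estimated at well over a dozen steps.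
- Comparison: Alternative 1 is better in stereochemical certainty. The chosen plan sets against it a seven-step route in which both Z alkenes are bought in the starting ring and never have to be constructed.

**Alternative 2:** The cut is C6–C7. 12-Bromo-(2Z,6Z)-farnesal A4 would be treated with CrCl2 (divalent chromium). The resulting allylchromium adds through its internal carbon to the aldehyde and gives trienol A3 with the ring, both stereocenters and an isopropenyl group on C7.
- Merits: one step forms the ring and both stereocenters, and the disconnection follows the biogenetic pattern. A3 is 6,7-trans, so a Mitsunobu coupling with 13 would invert C6 and install the ester in one operation. That end game is more direct than separate reduction and acylation.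
- Weak points: the isopropenyl group must then be hydrogenated in the presence of two trisubstituted alkenes (RhCl(PPh3)3, H2). The cyclization gives racemic material, and enantioselective variants of this ring closure are not reliable. A4 is not an article of commerce, needs both Z alkenes built and a terminal allylic functionalization, and its Z enal isomerizes readily. Mitsunobu inversion at a hindered allylic carbinol can transpose.
- Comparison: Alternative 2 is better in forming the ring and both stereocenters together. The chosen plan offers control of absolute configuration by one catalytic reduction and a Z,Z skeleton that needs no olefin synthesis.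

**Alternative 3:** The cut is C1=C10, with sulfur inserted between the two carbons. The eleven-membered cyclic sulfone A6 would be halogenated at an alpha carbon in situ (KOH, CCl4, t-BuOH) and the episulfone would lose SO2 to give A5, the TBS ether of 10.
- Merits: an eleven-membered thiacycle closes more easily than a ten-membered carbocycle, and C6 and C7 are in place before the contraction. The product needs only desilylation and acylation.
- Weak points: the geometry of the new trisubstituted C1=C10 is decided in the least controllable step, and Z selectivity for a trisubstituted alkene formed by ring contraction cannot be assumed. Halogenation must choose between the C1 methylene and the C10 methine. Dichlorocarbene formed from CCl4 and base can add to C4=C5. A6 itself requires a long stereocontrolled synthesis.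
- Comparison: Alternative 3 is better in having no competing sigmatropic pathway and in securing the stereocenters before ring formation. The chosen plan has C1=C10 fixed as Z from the first compound and is much shorter.

Key step: step 3

Assumption 1: commercial 1,5-dimethylcycloocta-1,5-diene contains some 1,6-dimethyl isomer; 1 is taken as the 1,5-isomer after fractional distillation, and any isomeric ketone is removed by chromatography at the stage of 2.

Assumption 2: the hand of the hydrogenation catalyst in step 4 is the one that gives the configuration drawn for 10, the relative configuration being assigned by analogy with the reduction of 2-alkylcycloalkanones to cis-2-alkylcycloalkanols. Both enantiomers of the catalyst are equally available.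

## Route

Step 1
Reactants: 1 (1Z,5Z)-1,5-dimethylcycloocta-1,5-diene
Product: 2 (2Z,6Z)-3,7-dimethylcycloocta-2,6-dien-1-one
Conditions: CrO3, 3,5-dimethylpyrazole, CH2Cl2, −20 °C, partial conversion, 1 recovered
Reagents that add atoms: chromium trioxide, O=[Cr](=O)=O
Why: Allylic oxidation with the CrO3–3,5-dimethylpyrazole complex (hexavalent chromium) attacks the ring CH2 attached to the CH= end of a trisubstituted alkene, as in the 7-oxidation of Δ5-steroids, and gives the beta-methyl enone. The two such CH2 groups of 1 are equivalent by symmetry, so one mono-ketone is expected, and stopping early spares the second alkene and the activated C9 methylene of 2.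

Step 2
Reactants: 2 (2Z,6Z)-3,7-dimethylcycloocta-2,6-dien-1-one; 3 2-bromo-3-methylbut-1-ene
Product: 6 racemic (2Z,6Z)-3,7-dimethyl-1-(3-methylbut-1-en-2-yl)cycloocta-2,6-dien-1-ol, via 3-methylbut-1-en-2-yllithium 4 (not isolated), via dichloro(3-methylbut-1-en-2-yl)cerium 5 (not isolated)
Conditions: 3, t-BuLi (2 equiv), THF, −78 °C; anhydrous CeCl3, THF, −78 °C; then 2, −78 °C; aq. NH4Cl
Reagents that add atoms: none
Why: Bromine–lithium exchange followed by transmetalation gives a weakly basic organocerium reagent, whose 1,2-addition to the enolizable, beta,beta-disubstituted enone should outrun deprotonation at C9 and conjugate addition. The new carbinol center forms as a racemate, which does not matter because it becomes the carbonyl carbon in step 3.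

Step 3
Reactants: 6 racemic (2Z,6Z)-3,7-dimethyl-1-(3-methylbut-1-en-2-yl)cycloocta-2,6-dien-1-ol
Product: 9 racemic (2Z,6Z)-3,7-dimethyl-10-(propan-2-yl)cyclodeca-2,6-dien-1-one, via potassium salt of the carbinol 7 (not isolated), via ring-expanded potassium enolate 8 (not isolated)
Conditions: KH, 18-crown-6, THF, 0 °C to rt; then aq. NH4Cl, −78 °C
Reagents that add atoms: none
Why: KH gives the potassium alkoxide 7, and 18-crown-6 loosens the ion pair so that the C6–C9 bond, which is beta to the oxyanion and allylic to C10=C1, is strongly weakened. C9 then moves from C6 to the unsubstituted vinyl terminus C8, either in a concerted suprafacial [1,3] shift or by heterolysis to a cross-conjugated dienone tethered to a 2-methylallyl anion that re-adds in conjugate fashion, and the resulting enolate 8 is protonated at C7 on cold quench to give 9. The closest known reaction is the alkoxide-accelerated [1,3] sigmatropic two-carbon ring expansion of potassium 1-vinylcycloalk-3-en-1-olates to cycloalk-5-enones, here run on a substrate with one more ring alkene next to the carbinol. The ten-membered ring is closed by endo attack of C9 on the terminal carbon of the vinyl ketone unit (10-endo-trig in the stepwise picture), so the eight-membered ring grows by C7 and C8. No stereocenter is controlled here: C6 becomes the carbonyl carbon and C7 arises by protonation of 8 as a racemate, which step 4 is designed to accept. The step needs [1,3] over [3,3] selectivity, and the substrate helps because the cis ring alkene and the short C2–C5 tether allow only a boat-like array of C8, C7, C6, C9, C10 and C1 in which the C7 isopropyl and C10 methyl groups eclipse, while C8–C9 bonding has no such clash. It also needs C8 rather than C4 as acceptor, which follows from C4 being fully substituted and held in the ring whereas C8 is a free CH2 terminus that can align with the breaking bond. The Z geometry of C1=C10 is kept because C9 stays part of a cisoid 2-methylallyl unit joined to C1 (the cis form is also the preferred form of an allylpotassium), and C4=C5 is not part of the migrating array.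

Step 4
Reactants: 9 racemic (2Z,6Z)-3,7-dimethyl-10-(propan-2-yl)cyclodeca-2,6-dien-1-one
Product: 10 (1R,2Z,6Z,10S)-3,7-dimethyl-10-(propan-2-yl)cyclodeca-2,6-dien-1-ol, that is (6R,7S)-germacra-1(10)Z,4Z-dien-6-ol
Conditions: H2 (8 atm), RuCl2(tolbinap)(dpen) (0.5 mol%; diastereomer with diphosphine and diamine of opposite descriptors, enantiomer as required for 10), t-BuOK, i-PrOH, 25 °C
Reagents that add atoms: none
Why: This is a Noyori-type carbonyl-selective hydrogenation under dynamic kinetic resolution: t-BuOK epimerizes C7 through the cross-conjugated enolate while the diphosphine/diamine ruthenium hydride reduces only C=O and leaves both trisubstituted alkenes. Hydride goes to the outer face of C6 anti to the isopropyl group of the fast-reacting (7S) ketone, the sense that gives cis-2-alkylcycloalkanols, so C6 (R) and C7 (S) are set together with oxygen and isopropyl cis.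

Step 5
Reactants: 11 vanillic acid
Product: 13 4-[(tert-butyldimethylsilyl)oxy]-3-methoxybenzoic acid, via tert-butyldimethylsilyl 4-[(tert-butyldimethylsilyl)oxy]-3-methoxybenzoate 12 (not isolated)
Conditions: TBSCl (2.5 equiv), imidazole, DMF, rt; then AcOH/THF/H2O, rt
Reagents that add atoms: tert-butyldimethylsilyl chloride, CC(C)(C)[Si](C)(C)Cl
Why: Imidazole-promoted silylation covers both the phenol and the acid, and the silyl ester is far more labile to aqueous acetic acid than the aryl silyl ether, so only the acid is released.

Step 6
Reactants: 10 (1R,2Z,6Z,10S)-3,7-dimethyl-10-(propan-2-yl)cyclodeca-2,6-dien-1-ol; 13 4-[(tert-butyldimethylsilyl)oxy]-3-methoxybenzoic acid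
Product: 14 (1R,2Z,6Z,10S)-3,7-dimethyl-10-(propan-2-yl)cyclodeca-2,6-dien-1-yl 4-[(tert-butyldimethylsilyl)oxy]-3-methoxybenzoate
Conditions: DCC, DMAP, CH2Cl2, 0 °C to rt
Reagents that add atoms: none
Why: In this Steglich esterification the acyl group is transferred to the oxygen of 10 by way of the acylpyridinium ion, so the C6–O bond is never broken and the configuration is retained. The masked phenol cannot compete as a nucleophile, and the conditions are neutral enough to avoid ionizing the allylic system.

Step 7
Reactants: 14 (1R,2Z,6Z,10S)-3,7-dimethyl-10-(propan-2-yl)cyclodeca-2,6-dien-1-yl 4-[(tert-butyldimethylsilyl)oxy]-3-methoxybenzoate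
Product: 15 (1R,2Z,6Z,10S)-3,7-dimethyl-10-(propan-2-yl)cyclodeca-2,6-dien-1-yl 4-hydroxy-3-methoxybenzoate (CNP0306317.1)
Conditions: TBAF, AcOH, THF, 0 °C
Reagents that add atoms: none
Why: Fluoride cleaves the aryl silyl ether. Acetic acid buffers the phenoxide so that it does not attack the ester, and neither the allylic benzoate nor the alkenes react under these conditions.

## Compound list

1 | (1Z,5Z)-1,5-dimethylcycloocta-1,5-diene | C1/C=C(/C)CC/C=C(/C)C1 | starting material
2 | (2Z,6Z)-3,7-dimethylcycloocta-2,6-dien-1-one | O=C1/C=C(/C)CC/C=C(/C)C1 | intermediate
3 | 2-bromo-3-methylbut-1-ene | C=C(Br)C(C)C | starting material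
4 | 3-methylbut-1-en-2-yllithium | [Li]C(=C)C(C)C | intermediate
5 | dichloro(3-methylbut-1-en-2-yl)cerium | Cl[Ce](Cl)C(=C)C(C)C | intermediate
6 | racemic (2Z,6Z)-3,7-dimethyl-1-(3-methylbut-1-en-2-yl)cycloocta-2,6-dien-1-ol | OC1(C(=C)C(C)C)/C=C(/C)CC/C=C(/C)C1 | intermediate
7 | potassium (2Z,6Z)-3,7-dimethyl-1-(3-methylbut-1-en-2-yl)cycloocta-2,6-dien-1-olate | [K+].[O-]C1(C(=C)C(C)C)/C=C(/C)CC/C=C(/C)C1 | intermediate
8 | potassium (2Z,6Z)-3,7-dimethyl-10-(propan-2-yl)cyclodeca-1(10),2,6-trien-1-olate (enolate geometry not defined) | [K+].[O-]C1=C(C(C)C)CC/C(C)=C\CC/C(C)=C\1 | intermediate
9 | racemic (2Z,6Z)-3,7-dimethyl-10-(propan-2-yl)cyclodeca-2,6-dien-1-one | O=C1/C=C(/C)CC/C=C(/C)CCC1C(C)C | intermediate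
10 | (1R,2Z,6Z,10S)-3,7-dimethyl-10-(propan-2-yl)cyclodeca-2,6-dien-1-ol | O[C@H]1/C=C(/C)CC/C=C(/C)CC[C@H]1C(C)C | intermediate
11 | vanillic acid (4-hydroxy-3-methoxybenzoic acid) | COc1cc(C(=O)O)ccc1O | starting material
12 | tert-butyldimethylsilyl 4-[(tert-butyldimethylsilyl)oxy]-3-methoxybenzoate | COc1cc(C(=O)O[Si](C)(C)C(C)(C)C)ccc1O[Si](C)(C)C(C)(C)C | intermediate
13 | 4-[(tert-butyldimethylsilyl)oxy]-3-methoxybenzoic acid | COc1cc(C(=O)O)ccc1O[Si](C)(C)C(C)(C)C | intermediate
14 | (1R,2Z,6Z,10S)-3,7-dimethyl-10-(propan-2-yl)cyclodeca-2,6-dien-1-yl 4-[(tert-butyldimethylsilyl)oxy]-3-methoxybenzoate | COc1cc(C(=O)O[C@H]2/C=C(/C)CC/C=C(/C)CC[C@H]2C(C)C)ccc1O[Si](C)(C)C(C)(C)C | intermediate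
15 | (1R,2Z,6Z,10S)-3,7-dimethyl-10-(propan-2-yl)cyclodeca-2,6-dien-1-yl 4-hydroxy-3-methoxybenzoate | COc1cc(C(=O)O[C@H]2/C=C(/C)CC/C=C(/C)CC[C@H]2C(C)C)ccc1O | target

## Step count and risks

Total step count: 7. Longest linear sequence: 6 steps (steps 1, 2, 3, 4, 6 and 7 from 1); step 5 is a one-step branch from 11.

**Step 3 (key step).**
- Most likely failure: the alkoxide follows the [3,3] course (C8 bonding to C1, an eight-membered ketone), bonds at C4 with ring contraction, or fragments without re-closure. All of these start from the same weakened C6–C9 bond, and only the position of recombination differs.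
- Fallback, from 6 back to 9: 6 is silylated (TMSCl, imidazole, DMF) to trimethyl{[(2Z,6Z)-3,7-dimethyl-1-(3-methylbut-1-en-2-yl)cycloocta-2,6-dien-1-yl]oxy}silane F1. F1 is passed through a hot tube at short contact time (about 300–350 °C, flow pyrolysis), where the neutral siloxy [1,3] shift known for trimethylsilyl ethers of 1-vinylcycloalk-3-enols should give the ring-expanded trimethylsilyl enol ether F2. TBAF/AcOH then releases 9.
- What this changes: the neutral, diradical-like pathway removes the ion-pair chemistry, that is, conjugate addition at C4 and base-induced isomerization. The thermal [3,3] shift still competes in this variant, and the contact time must be short because the product is a cyclodeca-1,5-diene that can undergo Cope rearrangement.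

**Step 1.**
- Most likely failure: hydrogen abstraction at the CH2 next to the methyl-bearing alkene carbon (regioisomeric enones), a second oxidation at the other alkene or at the doubly activated C9 methylene, and drift of the skipped alkene into conjugation on work-up.
- Fallback, from 1 back to 2: mono-epoxidation with mCPBA (1 equiv, CH2Cl2, 0 °C) gives (4Z)-1,5-dimethyl-9-oxabicyclo[6.1.0]non-4-ene F3. Sodium phenylselenide, made from (PhSe)2 and NaBH4 in EtOH, opens the epoxide at its less substituted carbon to give (5Z)-1,5-dimethyl-2-(phenylselanyl)cyclooct-5-en-1-ol F4. H2O2 oxidizes this to the selenoxide F5, whose syn elimination can only run away from the tertiary carbinol and gives (2Z,5Z)-1,5-dimethylcycloocta-2,5-dien-1-ol F6. Oxidative 1,3-transposition of this tertiary allylic alcohol with pyridinium chlorochromate, [C5H5NH][CrO3Cl], in CH2Cl2 (Babler–Dauben oxidation) places the carbonyl at the required carbon and gives 2. The oxygen position is then fixed by the epoxide and not by the selectivity of a C–H abstraction.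

**Step 4.**
- Most likely failure: epimerization of the hindered C7–H is slower than reduction of the slow-reacting enantiomer, which erodes the diastereomer and enantiomer ratio; gamma-deprotonation of the enone by t-BuOK scrambles the C4=C5 geometry; or facial discrimination is poor in a flexible ten-membered ring that differs from the cyclohexanone models.
- Fallback, from 9 back to 10: Luche reduction (NaBH4, CeCl3·7H2O, MeOH, −78 °C) should attack anti to the isopropyl group and give the racemic cis alcohol F7. Lipase-catalysed acylation (Candida antarctica lipase B, vinyl acetate, hexane) would then serve as a kinetic resolution. By the usual enantiopreference of lipases for secondary alcohols, with the alpha-branched C7 side as the large group and the vinylic C5 side as the medium group, the (6S,7R) antipode is expected to be converted into acetate F8 while 10 is recovered. The fallback gives up half of the material but needs neither base nor a match between catalyst and ring.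

**Step 2.**
- Most likely failure: deprotonation of the C9 methylene (alpha to the carbonyl and allylic) by incompletely transmetalated vinyllithium, followed by return of ketone that has moved into conjugation, or sluggish addition of the branched vinyl group.
- Fallback, from 2 back to 6: the small and far less basic ethynylmagnesium bromide (HC≡CMgBr, CeCl3, THF, −78 °C) adds to give (2Z,6Z)-1-ethynyl-3,7-dimethylcycloocta-2,6-dien-1-ol F9. Copper-catalysed, hydroxyl-directed carbomagnesiation (i-PrMgCl, CuI, THF) then delivers the isopropyl group to the internal alkyne carbon and, after protonation, gives 6.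

**Step 6.**
- Most likely failure: slow acyl transfer to the hindered alcohol, which sits between the isopropyl-bearing carbon and the ring alkene, with rearrangement of the O-acylisourea to an N-acylurea, or ionization of the allylic system on prolonged reaction.
- Fallback, from 13 back to 14: 13 is converted with oxalyl chloride and catalytic DMF into 4-[(tert-butyldimethylsilyl)oxy]-3-methoxybenzoyl chloride F10. Alcohol 10 is deprotonated with LiN(SiMe3)2 in THF at −78 °C, and the lithium alkoxide is acylated by F10 to give 14. Acylation of the preformed alkoxide does not depend on the nucleophilicity of the neutral alcohol.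

## Further compounds

F1 | step 3 | trimethyl{[(2Z,6Z)-3,7-dimethyl-1-(3-methylbut-1-en-2-yl)cycloocta-2,6-dien-1-yl]oxy}silane | C[Si](C)(C)OC1(C(=C)C(C)C)/C=C(/C)CC/C=C(/C)C1
F2 | step 3 | {[(2Z,6Z)-3,7-dimethyl-10-(propan-2-yl)cyclodeca-1(10),2,6-trien-1-yl]oxy}trimethylsilane | C[Si](C)(C)OC1=C(C(C)C)CC/C(C)=C\CC/C(C)=C\1
F3 | step 1 | (4Z)-1,5-dimethyl-9-oxabicyclo[6.1.0]non-4-ene (cis-fused, racemic) | CC12CC/C=C(/C)CCC1O2
F4 | step 1 | (5Z)-1,5-dimethyl-2-(phenylselanyl)cyclooct-5-en-1-ol (trans, racemic) | CC1(O)CC/C=C(/C)CCC1[Se]c1ccccc1
F5 | step 1 | (5Z)-1,5-dimethyl-2-(phenylseleninyl)cyclooct-5-en-1-ol | CC1(O)CC/C=C(/C)CCC1[Se](=O)c1ccccc1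
F6 | step 1 | (2Z,5Z)-1,5-dimethylcycloocta-2,5-dien-1-ol (racemic) | CC1(O)/C=C\C/C(C)=C\CC1
F7 | step 4 | racemic cis-(2Z,6Z)-3,7-dimethyl-10-(propan-2-yl)cyclodeca-2,6-dien-1-ol (racemate of 10, relative configuration shown) | O[C@H]1/C=C(/C)CC/C=C(/C)CC[C@H]1C(C)C
F8 | step 4 | (1S,2Z,6Z,10R)-3,7-dimethyl-10-(propan-2-yl)cyclodeca-2,6-dien-1-yl acetate | CC(=O)O[C@@H]1/C=C(/C)CC/C=C(/C)CC[C@@H]1C(C)C
F9 | step 2 | (2Z,6Z)-1-ethynyl-3,7-dimethylcycloocta-2,6-dien-1-ol (racemic) | OC1(C#C)/C=C(/C)CC/C=C(/C)C1
F10 | step 6 | 4-[(tert-butyldimethylsilyl)oxy]-3-methoxybenzoyl chloride | COc1cc(C(Cl)=O)ccc1O[Si](C)(C)C(C)(C)C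
A1 | alternative 1 | tert-butyldimethylsilyl ether of (6R,7S)-2-(phenylsulfonyl)germacra-1(10)Z,4Z-dien-6-ol (C2 epimers) | CC(C)(C)[Si](C)(C)O[C@H]1/C=C(/C)CC(S(=O)(=O)c2ccccc2)/C=C(/C)CC[C@H]1C(C)C
A2 | alternative 1 | tert-butyl{[(2Z,4R,5S,8Z)-1-chloro-2,8-dimethyl-10-(phenylsulfonyl)-5-(propan-2-yl)deca-2,8-dien-4-yl]oxy}dimethylsilane | ClC/C(C)=C\[C@H](O[Si](C)(C)C(C)(C)C)[C@H](C(C)C)CC/C(C)=C\CS(=O)(=O)c1ccccc1
A3 | alternative 2 | 6,7-trans-(1(10)Z,4Z)-germacra-1(10),4,11-trien-6-ol (racemic, drawn as 6R,7S) | O[C@@H]1/C=C(/C)CC/C=C(/C)CC[C@H]1C(C)=C
A4 | alternative 2 | (2Z,6Z,10E)-12-bromo-3,7,11-trimethyldodeca-2,6,10-trienal | O=C/C=C(/C)CC/C=C(/C)CC/C=C(\C)CBr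
A5 | alternative 3 | tert-butyldimethylsilyl ether of (6R,7S)-germacra-1(10)Z,4Z-dien-6-ol | CC(C)(C)[Si](C)(C)O[C@H]1/C=C(/C)CC/C=C(/C)CC[C@H]1C(C)C
A6 | alternative 3 | eleven-membered cyclic sulfone with sulfur between C1 and C10 of the silyl-protected (6R,7S) skeleton (C10 epimers) | CC(C)(C)[Si](C)(C)O[C@H]1/C=C(/C)CCCS(=O)(=O)C(C)CC[C@H]1C(C)C
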